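Each coupling partner charged stays on the books: it stands free, dormant or in idle adduct, or it has gone into target.

solid substrate 0.50 mM; coupling partner 0.550 mM; time 12 s

    solid substrate ⇌ dissolved substrate, rate k1*(cs1 - [dissolved substrate]) while solid is left; crystals form when [dissolved substrate] > cs1 (cs1 = 0.30 mM, k1 = 0.32 s⁻¹)
    dissolved substrate + coupling partner → target (k2 = 64000 M⁻¹ s⁻¹)
    2 dissolved substrate → side product (k3 = 39000 M⁻¹ s⁻¹)
    solid product ⇌ target, rate k4*(cs4 - [target]) while solid is left; crystals form when [target] > cs4 (cs4 = 0.21 mM, k4 = 3.7 s⁻¹)
    coupling partner + target ⇌ idle adduct, settled at all times (K5 = 560 M⁻¹)
    coupling partner ⇌ dormant form (K6 = 6.4, k6 = 0.44 s⁻¹)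
    solid substrate → decomposition product (k7 = 6.5 × 10⁻⁵ s⁻¹)

- percentages count the solid substrate that a species holds: one side product counts as two
- target is meant together with its solid product and idle adduct
- two of one species on the left: rate k times its square, two consumed each time
- solid, in amounts per volume of the solution: solid substrate, solid product
- at the start none of the solid substrate is in solution
- run time (flask): 12 s

- amount of target and solid product and idle adduct together at 12 s, in percent of the solid substrate charged
- the change that raises the amount of target and solid product and idle adduct together at 12 s, in percent of the solid substrate charged most ("none" if none brings more than 2 percentage points) (north-west / north / west / north-east / none)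
- amount of target and solid product and idle adduct together at 12 s, in percent of the solid substrate charged, after north

- north-west: doubling the dissolution coefficient of step 1, all else as stated
- north: doubling the solubility in step 1, all else as stated
- west: doubling the dissolution coefficient of step 4, all else as stated
- north-east: doubling the amount of coupling partner, all else as stated

I assume the solution stays nearly empty, so the solid gives a constant, zero-order feed F, the dissolution coefficient times the solubility, 0.0960 mM s⁻¹, and is gone at t_d = 5.21 s. Free partner then falls by its forward dormant rate, k times its concentration, plus F. Integrating from the charge c, it reaches zero at t_r = (ln(1 + kc/F))/k = 2.86 s, the run-out time, which is earlier than t_d.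

In this reckoning, the feed makes 0.275 mM of target up to t_r. From then until t_d, I let the remaining dormant form return at k/K, with K the equilibrium constant of the dormant step, which adds 0.0444 mM, and I let the other dissolved substrate become side product. That gives 63.8%.

North doubles the solubility of the solid substrate and so doubles F, which moves t_r to 1.85 s and gives 73.2%. North-west doubles F too. West moves material between target and solid product, both inside the count. Doubling the partner moves t_r to 4.09 s and gives 89.4%, so I choose north-east.

The forecast says 64%, north-east and 75% after north, holding that “Doubling the partner helps most”.

The flask gives 63.9%, north-east with a gain of 28 percentage points, and 72.2% after north.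

In this flask t_r comes at 2.86 s, earlier than t_d at 5.21 s, and side product stands at 36.1% at the end. In the neighbour charged with 0.22 mM of coupling partner, t_r is 1.58 s, again earlier than t_d, and the same reckoning gives 33.8%; that neighbour holds 31.8% of target, all its forms counted, with side product at 68.1%.

The numbers are invented; no experiment stands behind them.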